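A one-step world has a single clock, but in the flask below, where a starting complex takes up an incoming ligand and gives off a leaving ligand, the readings of the complex with one exchanged show two.

all flasks: starting complex 0.30 M

| run | incoming ligand | remark | time |
|---|---|---|---|
| cedar | 0.35 M | run made earlier |  |
| oak | 1.1 M | run made earlier |  |
| Sunday's | 0.250 M |  | 3.0 h |
| Tuesday's | 0.400 M |  | 3.0 h |
| Friday's | 0.500 M |  | 3.0 h |
| Saturday's | 0.800 M |  | 3.0 h |

| cedar: time / h | cedar: complex with one exchanged / % | oak: time / h | oak: complex with one exchanged / % |
|---|---|---|---|
| 0.200 | 77 | 0.250 | 52 |
| 0.667 | 74 | 0.417 | 50 |
| 1.00 | 67 | 0.667 | 50 |
| 1.50 | 66 | 1.00 | 47 |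
| 2.50 | 60 | 2.00 | 43 |
| 3.00 | 58 | 3.00 | 40 |

(readings scatter by 1.5 percentage points)

- steps thought possible: starting complex + incoming ligand <-> leaving ligand + complex with one exchanged; complex with one exchanged <-> isomer of the product; complex with one exchanged + incoming ligand <-> leaving ligand + complex with two exchanged
- "hardly changes" means that all values lie within two and a half points (for a concentration: within two and a half percent of the largest)

- amount of complex with one exchanged at the end, in percent of the starting complex charged for Sunday's, Tuesday's, Friday's, Saturday's, in this order
- the shape of the row from first to last (falls all the way / falls, then rises / rises, then falls / hardly changes / rises all the way)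

The fast rung lies before the first reading: cedar, charged with 0.35 M of incoming ligand, already stands at 77% after 0.200 h, and oak, charged with 1.1 M, stands at 52% after 0.250 h, so the level reached depends on the charge.

The slow rung follows, and here something stays nearly constant. Late in cedar, the complex with one exchanged loses 0.0861 /h, and late in oak 0.0806 /h, although oak holds 3.14 times the ligand. This reading, λ, the fraction of the complex with one exchanged lost per hour late in a run, can therefore be frozen across the charges. A new flask should then keep 87.9% of its halfway amount by the end, so the differences along the row are looked for on the fast rung.

There, Sunday's flask charges less incoming ligand than starting complex, which makes the ligand the limiting reagent and caps the exchange at 83.3% of the complex charged. That cap stands above cedar's first reading, so it is not held against cedar directly; if Sunday's flask reaches the same share of its cap as cedar reaches of its whole charge, it ends near 48.3%, lower than cedar's last reading of 58%. Oak, with the larger charge of incoming ligand and the same charge of starting complex, ends lower than cedar. The reckoning made here is therefore a row that rises, then falls, with its top near cedar's charge.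

The forecast gave 50.5%, 57%, 55% and 47%, in its words “So the row rises, then falls”.

The flasks give 49.9%, 56.8%, 54.4% and 46.9%: the row rises, then falls, turning at 0.36 M.

    starting complex + incoming ligand ⇌ leaving ligand + complex with one exchanged (K = 43.3, k = 0.0598 /M/s)
    complex with one exchanged ⇌ isomer of the product (K = 0.657, k = 7.99 × 10⁻⁵ /s)
    complex with one exchanged + incoming ligand ⇌ leaving ligand + complex with two exchanged (K = 0.530, k = 0.122 /M/s)

In Sunday's flask at the end, the first exchange, taken by itself with both directions counted, relaxes with a half-life of 2.20 min, far shorter than the 2.4 h half-life of the complex with one exchanged under forward isomerisation alone. Sunday's complex with one exchanged goes from 56.1% at 1.50 h to 49.9% at 3.00 h, where λ reckons 49.3%. Saturday's flask goes from 51.7% to 46.9% over the same times, where λ reckons 45.4%.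

The data are simulated with made-up constants, noise included.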